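## Structural features

Target 13 is a single carbocycle, a cyclohexene, and its only other rings are the phenyl groups of two benzoates. C1 is a tertiary carbinol that also bears the benzoyloxymethyl carbon C7, C2=C3 is the ring alkene, C4 carries an allylic benzoate, and C5 and C6 carry free secondary hydroxyls (these atom labels are kept for every intermediate). The four stereocentres C4, C5, C6 and C1 are contiguous and read (1S,4R,5S,6S): O1 and O6 are cis, O5 is trans to O6, and O4 is cis to O5. The fragile points are the two benzoates, which migrate to neighbouring free hydroxyls or are cleaved under base (O4 to the cis O5, O7 to O1 or O6), and the allylic C4–O and tertiary allylic C1–O bonds, which can ionise in strong acid; any elimination leads towards an arene. The real difficulty is to fix the quaternary centre C1 in the absolute sense while telling five oxygens apart so that only O4 and O7 are acylated, and to place the O4/O5 cis pair on the ring face opposite O1 and O6. The key step exploits the fact that C1, with O1, C7 and the adjacent C2=C3, is the C4 position of a 4-hydroxy-4-substituted cyclohexa-2,5-dienone whose second enone arm, C5=C6, has taken up oxygen at C6 on the face of O1. An achiral quinol can therefore be desymmetrised by bridging O1 and C6 through one acetal carbon, which forms the cis-fused dioxolane ring of 7 and leaves the C2=C3–C4=O enone as the handle for C5 and C4.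

## Logic of the disconnections

13 ⇒ 12. O5 is silylated and O1/O6 are joined through one acetal carbon; in the forward sense one O5–Si bond and two acetal C–O bonds are broken. These three oxygens are exactly the ones that stay free in 13, and both masks are left over from earlier steps rather than added as separate protections. The gain is that 12 has no free hydroxyl next to a benzoate, so acyl migration cannot start before the last step. The forward step must remove an aldehyde-derived acetal and a silyl ether in one mildly acidic operation without moving a benzoate or ionising an allylic C–O bond.

12 ⇒ 11 + 2. The C4–O4 bond is cut on the alkyl side, with inversion at C4. Hydride addition to the C4 ketone is expected to place O4 trans to O5, whereas 13 has them cis, so simple O-acylation of 11 would lead to the C4 epimer of 13. Forming the ester by substitution at carbon corrects C4 and brings in the second benzoate in one step. The forward step must be a clean SN2 displacement at a secondary allylic carbon, without SN2' attack or elimination.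

11 ⇒ 10. The C4–H bond is cut, which returns the carbinol to the enone carbonyl that survives the key step. One stereocentre disappears and the O4 problem becomes a ketone reduction. The forward reduction must be 1,2-selective and should prefer one face; the route commits to the trans alcohol.

10 ⇒ 8. The C5–O5 bond is cut, back to the enol ether C4=C5. The α'-carbon of an enone is the natural site for electrophilic oxygen, and the silyl group of the enol ether reappears on O5 as its protecting group. The forward oxidation must attack C4=C5 and not C2=C3, from the face opposite O6.

8 ⇒ 7. The O4–Si bond is cut. Only C5 can lose a proton (C3 is vinylic, C1 is quaternary), so regiochemistry is not in question. The forward step must enolise a β-alkoxy ketone without expelling O6.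

7 ⇒ 4 + 5. The C6–O6 bond and the bond between O1 and the acetal carbon are cut, which opens the dioxolane ring. This is the strategic cut: every stereocentre vanishes, since 4 is achiral and 5 is a commodity aldehyde, and the carbocycle becomes a symmetrical dienone. The forward step must make a catalyst choose the C5=C6 arm over the enantiotopic C2=C3 arm; the cis relation of O1 and O6 then follows from the tether.

4 ⇒ 3. The C1–O1 bond is cut, which restores the arene. The tertiary carbinol is traded for a phenol and the ring becomes a bought item. The forward oxidation must deliver water to the para carbon and must not let the p-hydroxybenzyl ester ionise to a quinone methide, which rules out basic media.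

3 ⇒ 1 + 2. The C7–O7 bond is cut. Placing the benzoate before dearomatisation means that C7 never needs a protecting group. The forward esterification must select the aliphatic hydroxyl over the phenol without generating phenoxide. Acyl transfer under base would acylate the phenol first, so the ester is formed instead by attack of the carboxylate on C7.

## Other disconnections considered

Alternative 1: The cut is made at C4–O4 and C5–O5, both oxygens being traced to one molecule of O2 added to an arene. In the forward direction whole cells expressing toluene dioxygenase (an enzyme) oxidise bromobenzene A1 to the cis-dienediol (1S,2S)-3-bromocyclohexa-3,5-diene-1,2-diol A2; no ring is closed. When A2 is laid on 13 so that its diol has the absolute configuration of O4/O5, the carbinol next to the C–Br carbon becomes C4, the bromine falls on C3 and the unsubstituted alkene becomes C1=C6.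
- In its favour: the enzyme sets the absolute configuration very reliably, and the O4/O5 cis pair arrives in one step with no inversion. On this point the alternative is the better plan, since the chosen route needs an α'-oxidation, a reduction and an inversion to reach the same pair. Both plans buy the six-membered ring as an arene and are equal in skeletal economy.
- Against it here: O4 and O5 are born as an undifferentiated cis-diol and must later be told apart. The bromine sits where 13 has hydrogen and must be removed by reduction. The C1=C6 alkene could be cis-dihydroxylated anti to a protected O4/O5 diol, which would put O6 and O1 on the right face, but C1 would then be only a secondary carbinol; C7 would have to be added to a C1 ketone late and under substrate control.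
- Comparison: mechanistically both plans apply enantioselective catalysis to a flat, achiral six-membered ring, the enzyme to the arene and the phosphoric acid to the dearomatised dienone. The alternative is expected to be longer, of the order of eleven to thirteen operations against eight, and it needs fermentation equipment.

Alternative 2: The cut is a retro-Diels–Alder one through C1–C6 and C4–C5, with C7 and O4 kept joined as a lactone bridge. In the forward direction 3-hydroxy-2H-pyran-2-one A3 is deprotonated by a cinchona-alkaloid base such as quinidine (C20H24N2O2), and its pyronolate adds across (E)-hex-3-ene-2,5-dione A4 to give 7,8-trans-diacetyl-4-hydroxy-2-oxabicyclo[2.2.2]oct-5-en-3-one A5, which closes the carbocycle. The stereochemistry of A5 maps correctly on 13: the carbinol bridgehead is C1, the lactone carbonyl is C7, the ring oxygen is O4, and the two acetyl groups stand trans at C5 and C6 on the faces where O5 and O6 belong.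
- In its favour: two C–C bonds, the carbocycle and all four ring stereocentres are made in one catalytic step, and O4 is delivered with the right configuration. In stereochemical convergence this is the better plan, since the chosen key step fixes only C1 and C6.
- Against it here: C5 and C6 arrive as C-acetyl groups, so two Baeyer–Villiger oxidations are needed next to a strained alkene that the same peracid can epoxidise. The resulting O5/O6 acetates then stand beside the positions that must carry benzoates, and removing acetate while keeping benzoate in place without acyl migration is a weak point. The bicyclic lactone can lose CO2 by cycloreversion on warming. With a trans dienophile, the acetyl next to C1 must also take the orientation on the side of the alkene bridge, a diastereoselectivity on top of the enantioselectivity.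
- Comparison: the two key steps are mechanistically alike (a bifunctional organocatalyst holds both partners by hydrogen bonds) and equal in that respect, but the alternative makes C–C bonds while the chosen plan makes only C–O bonds on a bought ring. In step count the alternative is expected to be equal at best and probably longer, about nine to eleven operations from A3, which itself has to be prepared.

Alternative 3: The cut is the C3–C4 bond; O5 and O6 with their trans relationship are traced back to diethyl D-tartrate A6. In the forward direction CrCl2 with catalytic NiCl2 acts on the open-chain Z-iodoalkene aldehyde A7 (O1 as triethylsilyl ether, O7 benzoylated, O5/O6 as acetonide). Zerovalent nickel inserts into the C–I bond and passes the vinyl group to trivalent chromium, and C3 of the vinylchromium adds to the C4 aldehyde to close the cyclohexene A8 (Nozaki–Hiyama–Kishi reaction).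
- In its favour: C5 and C6 come from the chiral pool, so their absolute configuration depends on no catalyst; on this point the alternative is the better plan. The organochromium reagent tolerates the benzoate and the silyl ether, every oxygen is at its final oxidation level, and after ring closure only acylation of O4 and deprotection remain, an endgame equal in length to that of the chosen plan.
- Against it here: the acetonide spans a trans-diol on the ring being formed, so closure must build a strained trans-fused dioxolane–cyclohexene. The configuration at C4 comes from addition to an aldehyde under 1,2-induction only and may need the same inversion as in the chosen plan (equal, not better). The quaternary carbinol C1 must be built in the open chain by addition to a ketone beside the dioxolane, with uncertain diastereoselectivity, and the Z-iodoalkene must be installed next to it. The divalent chromium reagent is used in large excess and is toxic.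
- Comparison: the alternative forms a ring C–C bond by organometallic addition under substrate control, whereas the chosen plan forms no C–C bond and relies on catalyst control for C1/C6. It is clearly longer: A7 needs roughly ten steps from A6, about thirteen or more in total against eight.

Key step: step 3

Assumption: the enantiomer of the phosphoric acid is chosen so as to select the C5=C6 arm and give (1S,6S)-7; nothing else in the route depends on which one this is.

Remark: the configurations at C1 and C6 written for 7 were checked against 13 and agree (both S, O1 and O6 cis); the acetal carbon is written as its R epimer (isopropyl on the convex face), and either epimer would serve.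

## Steps

Step 1
Reactants: 1 4-hydroxybenzyl alcohol; 2 benzoic acid
Product: 3 4-hydroxybenzyl benzoate
Conditions: PPh3, DIAD, THF, 0 °C → rt
Reagents that add atoms: none
Why: Mitsunobu esterification: only the aliphatic hydroxyl is activated as an alkoxyphosphonium ion and only the carboxylic acid, far more acidic than the phenol, is deprotonated by the betaine, so the ester forms at C7 without base; phenoxide, which would expel benzoate as a p-quinone methide, is never generated, and 3 is taken on without storage.

Step 2
Reactants: 3 4-hydroxybenzyl benzoate
Product: 4 4-(benzoyloxymethyl)-4-hydroxycyclohexa-2,5-dien-1-one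
Conditions: PhI(OAc)2, MeCN/H2O (3:1), 0 °C
Reagents that add atoms: water, SMILES O
Why: Oxidative dearomatisation of a para-substituted phenol: the phenol oxygen binds to iodine, loss of iodobenzene leaves a phenoxenium-type cation, and water adds at the para carbon, which becomes C1 with O1; the medium stays acidic, so the labile p-hydroxybenzyl ester is not ionised through phenoxide, and C1 is not yet stereogenic because the two enone arms are enantiotopic.

Step 3
Reactants: 4 4-(benzoyloxymethyl)-4-hydroxycyclohexa-2,5-dien-1-one; 5 2-methylpropanal
Product: 7 (1S,6S)-1-(benzoyloxymethyl)-1,6-(2-methylpropylidenedioxy)cyclohex-2-en-4-one (cis-fused 2-isopropyl-1,3-dioxolane; acetal carbon R), via hemiacetal 6 (not isolated)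
Conditions: 3,3'-bis(2,4,6-triisopropylphenyl)-1,1'-binaphthyl-2,2'-diyl hydrogen phosphate (5 mol %, whichever enantiomer leads to the 1S,6S series), 5 (3 equiv), ClCH2CH2Cl, 30 °C
Reagents that add atoms: none
Why: The phosphoric acid activates 5, O1 adds to give hemiacetal 6 reversibly, and the hemiacetal hydroxyl then adds to C6 of the enone while the same phosphate holds both partners (P–OH to the C4 carbonyl, P=O to the O–H), followed by protonation at C5. The closest known reaction type is the chiral phosphoric acid catalysed acetalisation/oxa-Michael desymmetrisation of p-quinols and p-peroxyquinols with aldehydes. The 1,3-dioxolane closes by a 5-exo-trig oxa-Michael addition. The configuration of C6 relative to C1 is fixed by the tether, because the bridge O1–CH(iPr)–O can only reach the ring face that carries O1, hence the cis fusion. C1 becomes stereogenic through the choice of arm: the chiral pocket of the catalyst must direct the hemiacetal to C5=C6 and not to the enantiotopic C2=C3, and this choice alone sets the absolute configuration (1S,6S). The hemiacetal epimers interconvert faster than they cyclise and the isopropyl group should settle on the convex face, but the acetal carbon is removed in step 8 and its configuration is of no consequence. The selectivity needed is enantiotopic-group selectivity, and the substrate secures a clean test of it by being exactly mirror-symmetric, with two identical arms, no other acidic hydroxyl and a C7 benzoate that is a spectator. All atoms of 4 and 5 end up in 7.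

Step 4
Reactants: 7 (1S,6S)-1-(benzoyloxymethyl)-1,6-(2-methylpropylidenedioxy)cyclohex-2-en-4-one
Product: 8 (1S,6S)-1-(benzoyloxymethyl)-4-(tert-butyldimethylsilyloxy)-1,6-(2-methylpropylidenedioxy)cyclohexa-2,4-diene
Conditions: TBSOTf, Et3N, CH2Cl2, −78 → 0 °C
Reagents that add atoms: tert-butyldimethylsilyl trifluoromethanesulfonate (TBSOTf), SMILES CC(C)(C)[Si](C)(C)OS(=O)(=O)C(F)(F)F
Why: Soft enolisation: the silyl triflate silylates the carbonyl oxygen and Et3N removes a C5 proton, the only position that can enolise (C3 is vinylic, C1 is quaternary), giving the 2-silyloxy-1,3-diene without a free enolate, which limits β-elimination of O6; no stereocentre is formed.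

Step 5
Reactants: 8 (1S,6S)-1-(benzoyloxymethyl)-4-(tert-butyldimethylsilyloxy)-1,6-(2-methylpropylidenedioxy)cyclohexa-2,4-diene
Product: 10 (1S,5S,6S)-1-(benzoyloxymethyl)-5-(tert-butyldimethylsilyloxy)-1,6-(2-methylpropylidenedioxy)cyclohex-2-en-4-one (O5 trans to O6), via silyloxy epoxide 9 (not isolated)
Conditions: mCPBA, NaHCO3, CH2Cl2, −20 °C → rt
Reagents that add atoms: 3-chloroperoxybenzoic acid (mCPBA), SMILES O=C(OO)c1cccc(Cl)c1
Why: Rubottom oxidation: the electron-rich C4=C5 enol ether is epoxidised much faster than C2=C3 and from the face opposite the dioxolane bridge (O1, O6 and the acetal carbon shield the other face), so O5 ends up trans to O6; the silyloxy epoxide 9 opens to an oxocarbenium ion and a 1,4-silyl shift from O4 to O5 gives the α'-silyloxy enone.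

Step 6
Reactants: 10 (1S,5S,6S)-1-(benzoyloxymethyl)-5-(tert-butyldimethylsilyloxy)-1,6-(2-methylpropylidenedioxy)cyclohex-2-en-4-one
Product: 11 (1S,4S,5R,6S)-1-(benzoyloxymethyl)-5-(tert-butyldimethylsilyloxy)-1,6-(2-methylpropylidenedioxy)cyclohex-2-en-4-ol (O4 trans to O5)
Conditions: NaBH4, CeCl3·7H2O, MeOH, −78 °C
Reagents that add atoms: none
Why: Luche reduction, 1,2-selective for enones; in the favoured half-chair O5, O6 and C7 are pseudo-equatorial (the other half-chair would set C7 and the silyloxy group 1,3-diaxial) and the small hydride should add axially, anti to the axial H5, giving the equatorial C4 hydroxyl trans to O5 (4S). This is the C4 epimer of what the target needs, which is why step 7 is an inversion.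

Step 7
Reactants: 11 (1S,4S,5R,6S)-1-(benzoyloxymethyl)-5-(tert-butyldimethylsilyloxy)-1,6-(2-methylpropylidenedioxy)cyclohex-2-en-4-ol; 2 benzoic acid
Product: 12 (1S,4R,5R,6S)-4-benzoyloxy-1-(benzoyloxymethyl)-5-(tert-butyldimethylsilyloxy)-1,6-(2-methylpropylidenedioxy)cyclohex-2-ene (O4 cis to O5)
Conditions: PPh3, DIAD, PhMe, 0 °C → rt
Reagents that add atoms: none
Why: Mitsunobu esterification: the C4 alkoxyphosphonium ion is displaced by benzoate in an SN2 step with inversion, which brings O4 cis to O5 (4R) and installs the second benzoate in the same operation; SN2' attack at C2 is blocked by the neighbouring quaternary C1 and elimination towards C5 lacks an anti-periplanar hydrogen.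

Step 8
Reactants: 12 (1S,4R,5R,6S)-4-benzoyloxy-1-(benzoyloxymethyl)-5-(tert-butyldimethylsilyloxy)-1,6-(2-methylpropylidenedioxy)cyclohex-2-ene
Product: 13 [(1S,4R,5S,6S)-4-(benzoyloxy)-1,5,6-trihydroxycyclohex-2-en-1-yl]methyl benzoate
Conditions: CF3CO2H/H2O (4:1), CH2Cl2, 0 °C → rt
Reagents that add atoms: none
Why: Acid hydrolysis: protonation of an acetal oxygen opens the acetal at the acetal carbon (C1–O1 and C6–O6 stay intact, so no stereocentre is touched) and water releases the aldehyde, while the silyl ether is cleaved by protodesilylation; benzoates survive cold aqueous acid and the absence of base suppresses acyl migration.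

## Compound list

1 | 4-hydroxybenzyl alcohol | OCc1ccc(O)cc1 | starting material
2 | benzoic acid | O=C(O)c1ccccc1 | starting material
3 | 4-hydroxybenzyl benzoate | O=C(OCc1ccc(O)cc1)c1ccccc1 | intermediate
4 | 4-(benzoyloxymethyl)-4-hydroxycyclohexa-2,5-dien-1-one | O=C(OCC1(O)C=CC(=O)C=C1)c1ccccc1 | intermediate
5 | 2-methylpropanal | CC(C)C=O | starting material
6 | 4-(benzoyloxymethyl)-4-(1-hydroxy-2-methylpropoxy)cyclohexa-2,5-dien-1-one (hemiacetal, both epimers, not isolated) | CC(C)C(O)OC1(COC(=O)c2ccccc2)C=CC(=O)C=C1 | intermediate
7 | (1S,6S)-1-(benzoyloxymethyl)-1,6-(2-methylpropylidenedioxy)cyclohex-2-en-4-one (cis-fused 2-isopropyl-1,3-dioxolane, acetal carbon R) | O=C(OC[C@@]12C=CC(=O)C[C@@H]1O[C@@H](C(C)C)O2)c1ccccc1 | intermediate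
8 | (1S,6S)-1-(benzoyloxymethyl)-4-(tert-butyldimethylsilyloxy)-1,6-(2-methylpropylidenedioxy)cyclohexa-2,4-diene | O=C(OC[C@@]12C=CC(O[Si](C)(C)C(C)(C)C)=C[C@@H]1O[C@@H](C(C)C)O2)c1ccccc1 | intermediate
9 | (1S,4S,5S,6S)-4,5-epoxide of 8, epoxide oxygen on the face opposite the dioxolane (not isolated) | O=C(OC[C@@]12C=C[C@@]3(O[Si](C)(C)C(C)(C)C)O[C@H]3[C@@H]1O[C@@H](C(C)C)O2)c1ccccc1 | intermediate
10 | (1S,5S,6S)-1-(benzoyloxymethyl)-5-(tert-butyldimethylsilyloxy)-1,6-(2-methylpropylidenedioxy)cyclohex-2-en-4-one (O5 trans to O6) | O=C(OC[C@@]12C=CC(=O)[C@@H](O[Si](C)(C)C(C)(C)C)[C@@H]1O[C@@H](C(C)C)O2)c1ccccc1 | intermediate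
11 | (1S,4S,5R,6S)-1-(benzoyloxymethyl)-5-(tert-butyldimethylsilyloxy)-1,6-(2-methylpropylidenedioxy)cyclohex-2-en-4-ol (O4 trans to O5) | O=C(OC[C@@]12C=C[C@H](O)[C@@H](O[Si](C)(C)C(C)(C)C)[C@@H]1O[C@@H](C(C)C)O2)c1ccccc1 | intermediate
12 | (1S,4R,5R,6S)-4-benzoyloxy-1-(benzoyloxymethyl)-5-(tert-butyldimethylsilyloxy)-1,6-(2-methylpropylidenedioxy)cyclohex-2-ene (O4 cis to O5) | O=C(OC[C@@]12C=C[C@@H](OC(=O)c3ccccc3)[C@@H](O[Si](C)(C)C(C)(C)C)[C@@H]1O[C@@H](C(C)C)O2)c1ccccc1 | intermediate
13 | [(1S,4R,5S,6S)-4-(benzoyloxy)-1,5,6-trihydroxycyclohex-2-en-1-yl]methyl benzoate | O=C(OC[C@@]1(O)C=C[C@@H](OC(=O)c2ccccc2)[C@@H](O)[C@@H]1O)c1ccccc1 | target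

## Step count and least certain steps

Total step count: 8. Longest linear sequence: 8 steps (1 → 13).

Step 3 (key step). The most likely failure is insufficient discrimination between the two enantiotopic enone arms. Enantiomeric purity could also erode through reversible oxa-Michael addition (ring opening and re-closure on the other arm) if the reaction runs too long or too warm, and the branched aldehyde may turn over slowly. Fallback, setting out from 4 and coming back at 7: the same cascade is run without asymmetric induction, from 4 and 5 with diphenyl hydrogen phosphate. This gives 7 together with its mirror image, (1R,6R)-1-(benzoyloxymethyl)-1,6-(2-methylpropylidenedioxy)cyclohex-2-en-4-one F1. The two are separated by preparative chromatography on a chiral stationary phase and 7 re-enters the route at step 4. Catalyst control is thus replaced by resolution.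

Step 6. The most likely failure is poor or reversed facial selectivity of hydride delivery to C4, because the preference rests on a conformational argument (axial attack on the half-chair with pseudo-equatorial O5) and not on a steric block. Fallback, setting out from 10 and coming back at 12: hydride is delivered under reagent control by a Corey–Bakshi–Shibata reduction, with BH3·SMe2 and (S)- or (R)-1-methyl-3,3-diphenyltetrahydro-1H,3H-pyrrolo[1,2-c][1,3,2]oxazaborole, the antipode being chosen for attack on the face of the dioxolane. This should give the 4,5-cis alcohol, (1S,4R,5R,6S)-1-(benzoyloxymethyl)-5-(tert-butyldimethylsilyloxy)-1,6-(2-methylpropylidenedioxy)cyclohex-2-en-4-ol F2. F2 is benzoylated with retention (benzoyl chloride, pyridine, 4-(dimethylamino)pyridine) and rejoins the route at 12, so step 7 is bypassed. Any of this epimer that accompanies 11 in step 6 can be funnelled the same way, so both C4 epimers converge on 12.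

Step 4. The most likely failures are β-elimination of O6 from the enol derivative (a retro-oxa-Michael opening of the dioxolane that would erase C6 and return an achiral dienone) and activation of the acetal by the silyl triflate. Fallback, setting out from 7 and coming back at 10: the α'-oxygen is introduced without an enol ether by oxidative acyloxylation with Mn(OAc)3·2H2O and chloroacetic acid in hot benzene. This should place the acyloxy group on C5 anti to O6 and give (1S,5S,6S)-1-(benzoyloxymethyl)-5-(chloroacetoxy)-1,6-(2-methylpropylidenedioxy)cyclohex-2-en-4-one F3. The chloroacetate is removed with thiourea (2,6-lutidine, EtOH), which leaves the benzoate untouched, to give (1S,5S,6S)-1-(benzoyloxymethyl)-5-hydroxy-1,6-(2-methylpropylidenedioxy)cyclohex-2-en-4-one F4. Silylation (TBSCl, imidazole, DMF) returns to 10, so steps 4 and 5 are both replaced.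

Step 8. The most likely failures are benzoyl migration from O4 to the cis O5 once the silyl group has left, acid-promoted ionisation at the allylic positions, and incomplete hydrolysis of the aldehyde-derived acetal, which is far less labile than a ketal. Fallback, setting out from 12 and coming back at 13: the two masks are removed in stages under non-aqueous conditions. The acetal carbon is first transferred to propane-1,3-dithiol (BF3·OEt2, CH2Cl2, −40 °C), which frees O1 and O6 while O5 stays silylated and gives [(1S,4R,5S,6S)-4-(benzoyloxy)-5-(tert-butyldimethylsilyloxy)-1,6-dihydroxycyclohex-2-en-1-yl]methyl benzoate F5. Buffered HF·pyridine in THF at 0 °C then removes the silyl group and gives 13.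

Step 2. The most likely failures are ionisation of the p-hydroxybenzyl ester to a quinone methide, capture of the cation by acetate instead of water, and further oxidation of the quinol, all of which lower the mass balance. Fallback, setting out from 3 and coming back at 4: dye-sensitised photo-oxygenation (O2, visible light, 5,10,15,20-tetraphenylporphyrin, CH2Cl2, 0 °C) adds singlet oxygen to the phenol ring. This gives the p-peroxyquinol 4-(benzoyloxymethyl)-4-hydroperoxycyclohexa-2,5-dien-1-one F6, which is reduced in the same flask with PPh3 to 4.

## Further compounds

F1 | step 3 | (1R,6R)-1-(benzoyloxymethyl)-1,6-(2-methylpropylidenedioxy)cyclohex-2-en-4-one (mirror image of 7) | O=C(OC[C@]12C=CC(=O)C[C@H]1O[C@H](C(C)C)O2)c1ccccc1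
F2 | step 6 | (1S,4R,5R,6S)-1-(benzoyloxymethyl)-5-(tert-butyldimethylsilyloxy)-1,6-(2-methylpropylidenedioxy)cyclohex-2-en-4-ol (O4 cis to O5) | O=C(OC[C@@]12C=C[C@@H](O)[C@@H](O[Si](C)(C)C(C)(C)C)[C@@H]1O[C@@H](C(C)C)O2)c1ccccc1
F3 | step 4 | (1S,5S,6S)-1-(benzoyloxymethyl)-5-(chloroacetoxy)-1,6-(2-methylpropylidenedioxy)cyclohex-2-en-4-one | O=C(OC[C@@]12C=CC(=O)[C@@H](OC(=O)CCl)[C@@H]1O[C@@H](C(C)C)O2)c1ccccc1
F4 | step 4 | (1S,5S,6S)-1-(benzoyloxymethyl)-5-hydroxy-1,6-(2-methylpropylidenedioxy)cyclohex-2-en-4-one | O=C(OC[C@@]12C=CC(=O)[C@@H](O)[C@@H]1O[C@@H](C(C)C)O2)c1ccccc1
F5 | step 8 | [(1S,4R,5S,6S)-4-(benzoyloxy)-5-(tert-butyldimethylsilyloxy)-1,6-dihydroxycyclohex-2-en-1-yl]methyl benzoate | O=C(OC[C@@]1(O)C=C[C@@H](OC(=O)c2ccccc2)[C@@H](O[Si](C)(C)C(C)(C)C)[C@@H]1O)c1ccccc1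
F6 | step 2 | 4-(benzoyloxymethyl)-4-hydroperoxycyclohexa-2,5-dien-1-one | O=C(OCC1(OO)C=CC(=O)C=C1)c1ccccc1
A1 | alternative 1 | bromobenzene | Brc1ccccc1
A2 | alternative 1 | (1S,2S)-3-bromocyclohexa-3,5-diene-1,2-diol | BrC1=CC=C[C@H](O)[C@@H]1O
A3 | alternative 2 | 3-hydroxy-2H-pyran-2-one | O=C1OC=CC=C1O
A4 | alternative 2 | (E)-hex-3-ene-2,5-dione | CC(=O)/C=C/C(C)=O
A5 | alternative 2 | 7,8-trans-diacetyl-4-hydroxy-2-oxabicyclo[2.2.2]oct-5-en-3-one (C8 acetyl on the side of the alkene bridge) | O=C2[C@@]1(O)C=C[C@@H](O2)[C@@H](C(C)=O)[C@@H]1C(C)=O
A6 | alternative 3 | diethyl D-tartrate, (2S,3S) | CCOC(=O)[C@@H](O)[C@H](O)C(=O)OCC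
A7 | alternative 3 | open-chain Z-iodoalkene aldehyde (O1 triethylsilyl, O7 benzoyl, O5/O6 isopropylidene, C4 aldehyde) | O=C(OC[C@@](O[Si](CC)(CC)CC)(/C=C\I)[C@H]1OC(C)(C)O[C@@H]1C=O)c1ccccc1
A8 | alternative 3 | C4-hydroxy cyclohexene (O1 triethylsilyl, O7 benzoyl, O5/O6 isopropylidene) | O=C(OC[C@@]1(O[Si](CC)(CC)CC)C=C[C@@H](O)[C@H]3OC(C)(C)O[C@H]13)c1ccccc1
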